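**Assumptions**
- cis-2,3-Dimethylsuccinic anhydride (8) is commercial, or is made from meso-2,3-dimethylsuccinic acid with Ac2O.
- The quinidine-derived catalyst (DHQD)2AQN delivers the (2R,3S)-hemiester 9; the quinine-derived pseudo-enantiomer gives the opposite one.
- The Ru-catalysed dynamic kinetic reduction in Step 13 gives the threo (7''S,8''S) β-aryl ether.
- Simple reagents (TIPSCl, BnBr, MeOH and so on) are described in the "Reagents" line and are not numbered.

**Retrosynthesis**
1. Remove both aryl TIPS groups last, using fluoride.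
2. The threo β-aryl ether (C7''/C8'') comes from Ru-catalysed asymmetric transfer hydrogenation with dynamic kinetic resolution (ATH-DKR) of an α-aryloxy propiophenone. That ketone is made by SN2 of the syringyl phenol on α-bromo-propiovanillone.
3. The meso-type 2,3-dimethyl-1,4-diarylbutane (C8/C8') comes from desymmetrizing meso-2,3-dimethylsuccinic anhydride to a hemiester.
4. Each CH2–Ar is made from a carbonyl: the acid end by acid chloride/Negishi acylation, the ester end by Weinreb amide/ArMgBr, then hydrogenolysis.
5. No ring is constructed. All three arenes come from commercial aryl building blocks, and the backbone stereocentres are fixed first and never touched again.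

**Route**

Step 1
Reactants: 1 (4-bromo-2-methoxyphenol)
Product: 2 (4-bromo-2-methoxyphenyl TIPS ether)
Conditions: TIPSCl, imidazole, DMF, rt
Reagents that add atoms: TIPSCl, CC(C)[Si](Cl)(C(C)C)C(C)C
Why: Silylation of the phenol gives a group that survives ArMgBr/ArZnCl, Et3SiH/TFA, K2CO3 and Et3N/HCOOH, and is removed by fluoride at the end.

Step 2
Reactants: 3 (4-bromo-2,6-dimethoxyphenol)
Product: 4 (2-benzyloxy-5-bromo-1,3-dimethoxybenzene)
Conditions: BnBr, K2CO3, acetone, 60 °C
Reagents that add atoms: BnBr, BrCc1ccccc1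
Why: Williamson O-benzylation. The benzyl group is removed by hydrogenolysis in Step 11, which frees the syringyl phenol.

Step 3
Reactants: 5 (propiovanillone, 4'-hydroxy-3'-methoxypropiophenone)
Product: 6 (3'-methoxy-4'-TIPSO-propiophenone)
Conditions: TIPSCl, imidazole, DMF, rt
Reagents that add atoms: TIPSCl, CC(C)[Si](Cl)(C(C)C)C(C)C
Why: The phenol is protected so that the next bromination and the Step 12 alkylation do not involve it.

Step 4
Reactants: 6
Product: 7 (2-bromo-1-(3-methoxy-4-TIPSO-phenyl)propan-1-one, racemic)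
Conditions: CuBr2, EtOAc/CHCl3, reflux
Reagents that add atoms: CuBr2, Br[Cu]Br
Why: CuBr2 brominates aryl ketones selectively at the α-carbon through the enol and does not brominate the ring. The stereocentre is racemic, which is acceptable because it epimerizes in Step 13.

Step 5
Reactants: 8 (cis-2,3-dimethylsuccinic anhydride, meso)
Product: 9 ((2R,3S)-4-methoxy-2,3-dimethyl-4-oxobutanoic acid)
Conditions: MeOH (3–10 equiv), (DHQD)2AQN (10 mol%), MTBE or Et2O, –20 °C
Reagents that add atoms: methanol, CO
Why: Cinchona-alkaloid-catalysed enantioselective methanolysis of a meso anhydride differentiates the two enantiotopic carbonyls and sets both methyl stereocentres at once (C8 and C8').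

Step 6
Reactants: 9
Product: 10 (methyl (2S,3R)-4-chloro-2,3-dimethyl-4-oxobutanoate, used crude)
Conditions: (COCl)2, cat. DMF, CH2Cl2, 0 °C to rt; evaporate
Reagents that add atoms: oxalyl chloride, ClC(=O)C(=O)Cl
Why: The acid chloride is formed under base-free conditions so that no ketene forms and the α-stereocentre does not epimerize. The methyl ester is untouched.

Step 7
Reactants: 10; 2 (converted in situ to the aryl zinc chloride: Mg, THF, then ZnCl2)
Product: 11 (methyl (2S,3R)-4-aryl-2,3-dimethyl-4-oxobutanoate, aryl = 3-methoxy-4-TIPSO-phenyl)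
Conditions: Ar1ZnCl, Pd(PPh3)4 (5 mol%), THF, 0 °C to rt
Reagents that add atoms: none (the aryl group comes from 2)
Why: Negishi-type acylation is chemoselective for the acid chloride over the methyl ester and is mild enough to leave both α-stereocentres intact.

Step 8
Reactants: 11
Product: 12 (methyl (2S,3S)-4-aryl-2,3-dimethylbutanoate; the C7 CH2–Ar1 is formed)
Conditions: Et3SiH (3 equiv), TFA, CH2Cl2, 0 °C to rt
Reagents that add atoms: none
Why: Ionic hydrogenation of an electron-rich aryl ketone through the benzylic cation gives ArCH2. The ester and the aryl TIPS ether survive, and the former α-carbon is no longer epimerizable.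

Step 9
Reactants: 12
Product: 13 (Weinreb amide, N-methoxy-N-methyl (2S,3S)-4-aryl-2,3-dimethylbutanamide)
Conditions: MeNHOMe·HCl, i-PrMgCl, THF, –20 to 0 °C
Reagents that add atoms: N,O-dimethylhydroxylamine, CONC
Why: Magnesium amide aminolysis converts the ester to a Weinreb amide without epimerization.

Step 10
Reactants: 13; 4 (converted to Ar2MgBr: Mg, THF, reflux)
Product: 14 (aryl ketone: 4-benzyloxy-3,5-dimethoxyphenyl ketone of the Ar1–CH2–CH(Me)–CH(Me)– chain)
Conditions: Ar2MgBr (2–3 equiv), THF, 0 °C to rt
Reagents that add atoms: none (the aryl group comes from 4)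
Why: Weinreb ketone synthesis. The stable chelated intermediate prevents over-addition to the tertiary alcohol.

Step 11
Reactants: 14
Product: 15 (free syringyl phenol with Ar2CH2; the C7' CH2–Ar2 is formed and the benzyl group is lost)
Conditions: H2 (3 atm), 10% Pd/C, EtOAc/AcOH, cat. HClO4, 40 °C
Reagents that add atoms: none (H2 adds only H)
Why: Acid-promoted Pd/C hydrogenolysis reduces the aryl ketone to CH2 and cleaves the benzyl ether in the same step. The aryl TIPS ether is stable.

Step 12
Reactants: 15; 7
Product: 16 (α-aryloxy ketone, C8'' racemic)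
Conditions: K2CO3, acetone, 55 °C
Reagents that add atoms: none (7 is a numbered reactant)
Why: SN2 (Williamson-type) displacement of the α-bromoketone by the phenoxide forms the 4'–O–C8'' ether. The α-stereocentre is epimerizable and is resolved in the next step.

Step 13
Reactants: 16
Product: 17 (bis-TIPS ether with the (7''S,8''S) β-aryl ether alcohol)
Conditions: RuCl[(R,R)-TsDPEN](p-cymene) (2 mol%), HCOOH/Et3N (5:2), CH2Cl2, 30 °C
Reagents that add atoms: none (formate supplies only H)
Why: Noyori–Ikariya ATH with dynamic kinetic resolution. The α-aryloxy ketone epimerizes under Et3N/formate, and the (R,R)-catalyst reduces one enantiomer and one face selectively. This sets C7'' (S) and C8'' (S) together. It is the threo diastereomer, with the (R,R)-catalyst chosen for 7''S.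

Step 14
Reactants: 17
Product: 18 (target)
Conditions: TBAF, AcOH-buffered, THF, 0 °C to rt
Reagents that add atoms: none
Why: Fluoride cleaves both aryl TIPS ethers (Si–F driving force). The mild, buffered conditions leave the β-aryl ether and benzylic alcohol intact, and no stereocentre is touched.

**Compound list**

| No. | Name | SMILES | Role |
|---|---|---|---|
| 1 | 4-bromo-2-methoxyphenol | COc1cc(Br)ccc1O | starting material |
| 2 | 4-bromo-2-methoxyphenyl TIPS ether | COc1cc(Br)ccc1O[Si](C(C)C)(C(C)C)C(C)C | intermediate |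
| 3 | 4-bromo-2,6-dimethoxyphenol | COc1cc(Br)cc(OC)c1O | starting material |
| 4 | 2-benzyloxy-5-bromo-1,3-dimethoxybenzene | COc1cc(Br)cc(OC)c1OCc1ccccc1 | intermediate |
| 5 | propiovanillone | CCC(=O)c1ccc(O)c(OC)c1 | starting material |
| 6 | 3'-methoxy-4'-TIPSO-propiophenone | CCC(=O)c1ccc(O[Si](C(C)C)(C(C)C)C(C)C)c(OC)c1 | intermediate |
| 7 | 2-bromo-1-(3-methoxy-4-TIPSO-phenyl)propan-1-one (racemic) | CC(Br)C(=O)c1ccc(O[Si](C(C)C)(C(C)C)C(C)C)c(OC)c1 | intermediate |
| 8 | cis-2,3-dimethylsuccinic anhydride (meso) | C[C@H]1C(=O)OC(=O)[C@H]1C | starting material |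
| 9 | (2R,3S)-4-methoxy-2,3-dimethyl-4-oxobutanoic acid | OC(=O)[C@H](C)[C@H](C)C(=O)OC | intermediate |
| 10 | methyl (2S,3R)-4-chloro-2,3-dimethyl-4-oxobutanoate | ClC(=O)[C@H](C)[C@H](C)C(=O)OC | intermediate |
| 11 | keto ester (Ar1–C(=O)–CH(Me)–CH(Me)–CO2Me) | COc1cc(ccc1O[Si](C(C)C)(C(C)C)C(C)C)C(=O)[C@H](C)[C@H](C)C(=O)OC | intermediate |
| 12 | ester (Ar1–CH2–CH(Me)–CH(Me)–CO2Me) | COc1cc(C[C@H](C)[C@H](C)C(=O)OC)ccc1O[Si](C(C)C)(C(C)C)C(C)C | intermediate |
| 13 | Weinreb amide | COc1cc(C[C@H](C)[C@H](C)C(=O)N(C)OC)ccc1O[Si](C(C)C)(C(C)C)C(C)C | intermediate |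
| 14 | aryl ketone (Ar2 = 4-BnO-3,5-dimethoxyphenyl) | COc1cc(C[C@H](C)[C@H](C)C(=O)c2cc(OC)c(OCc3ccccc3)c(OC)c2)ccc1O[Si](C(C)C)(C(C)C)C(C)C | intermediate |
| 15 | syringyl phenol with Ar1-OTIPS | COc1cc(C[C@H](C)[C@H](C)Cc2cc(OC)c(O)c(OC)c2)ccc1O[Si](C(C)C)(C(C)C)C(C)C | intermediate |
| 16 | α-aryloxy ketone (C8'' racemic) | COc1cc(C[C@H](C)[C@H](C)Cc2cc(OC)c(OC(C)C(=O)c3ccc(O[Si](C(C)C)(C(C)C)C(C)C)c(OC)c3)c(OC)c2)ccc1O[Si](C(C)C)(C(C)C)C(C)C | intermediate |
| 17 | bis-TIPS (7''S,8''S) alcohol | COc1cc(C[C@H](C)[C@H](C)Cc2cc(OC)c(O[C@@H](C)[C@@H](O)c3ccc(O[Si](C(C)C)(C(C)C)C(C)C)c(OC)c3)c(OC)c2)ccc1O[Si](C(C)C)(C(C)C)C(C)C | intermediate |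
| 18 | (+)-(7''S,8S,8'R,8''S)-4,4''-dihydroxy-3,3',3'',5'-tetramethoxy-4',8''-oxy-8,8'-sesquineolignan-7''-ol | COc1cc(C[C@H](C)[C@H](C)Cc2cc(OC)c(O[C@@H](C)[C@@H](O)c3ccc(O)c(OC)c3)c(OC)c2)ccc1O | target |

**Totals**
- Total steps: 14 (steps 1–4 are parallel preparations of building blocks).
- Longest linear sequence: 10 steps (compound 8 to compound 18, Steps 5–14).

**Three steps most likely to fail**
1. **Step 13 (ATH-DKR).** Diastereoselectivity and ee for this α-aryloxy propiophenone are not guaranteed, and the reduction may give erythro.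
   - Fallback: replace the Ru catalyst with a ketoreductase (KRED) panel that performs DKR biocatalytically. The panel can be screened for threo-(S,S) selectivity, and 16 is used unchanged.
2. **Step 5 (desymmetrizing methanolysis).** The ee may be modest, or the sense of induction may be the opposite of the one assumed.
   - Fallback: open 8 with the lithium salt of (S)-4-benzyloxazolidin-2-one. Separate the two diastereomeric imide acids by chromatography, then convert the acid to the methyl ester and continue from 9.
3. **Step 10 (Weinreb ketone).** Excess ArMgBr can enolize the α-methyl ketone and epimerize C8', giving the dl diastereomer. Step 7 carries the same risk.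
   - Fallback: avoid carbonyl-α intermediates altogether. Reduce ester 12 with LiAlH4 to the primary alcohol, convert it to the bromide (CBr4/PPh3), and couple with Ar2MgBr under Li2CuCl4 (Kumada). This gives the protected core without any enolizable ketone.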